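The bond on which everything rests lies in ring B (the bromodimethylcyclohexane): it joins the CMe2 carbon to the ring CH2 next to the junction CH, and it is cut together with the C–Br bond. The key step exploits that CMe2 sits between CHBr and that CH2, and that the carbinol bridgehead of the 7-oxabicyclo[2.2.1]heptane can serve as the ipso carbon of a phenol (ring A). One bromonium-triggered cyclization of an open-chain enol acetate, (S)-3-(4-acetoxyphenyl)-7-methylocta-1,6-dienyl acetate, closes ring B and sets Br 1,4-trans to the junction substituent. The arene is then dearomatized, desymmetrized and bridged by bromoetherification.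

Key step: step 4

Assumption: the antipodes named for the diene ligand (step 2) and the lithium amide (step 10) are those expected from the usual facial models and would be exchanged for their mirror images if a trial run shows the opposite sense; the E/Z ratio of enol acetate 8 is taken as immaterial.

Step 1
Reactants: 1 5-bromo-2-methylpent-2-ene; 2 (E)-3-(dimethylamino)acrolein
Product: 5 (2E)-7-methylocta-2,6-dienal, via 4-methylpent-3-enylmagnesium bromide 3 (not isolated), via bromomagnesium alkoxide 1,2-adduct 4 (not isolated)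
Conditions: Mg, THF, rt → 40 °C; 2, THF, −20 → 0 °C; 1 M HCl, 0 °C
Reagents that add atoms: water, O
Why: Grignard 1,2-addition to the vinylogous formamide followed by acid-induced loss of the hydroxyl group and hydrolysis of the vinylogous iminium ion (three-carbon enal homologation) gives the conjugated (E)-enal under thermodynamic control, the aldehyde oxygen coming from water.

Step 2
Reactants: 5 (2E)-7-methylocta-2,6-dienal; 6 4-hydroxyphenylboronic acid
Product: 7 (3S)-3-(4-hydroxyphenyl)-7-methyloct-6-enal
Conditions: [RhCl(C2H4)2]2 (2.5 mol%), (R,R)-2,5-diphenylbicyclo[2.2.2]octa-2,5-diene (5.5 mol%), KOH (0.5 equiv), dioxane/H2O 10:1, 30 °C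
Reagents that add atoms: none
Why: Hayashi–Miyaura 1,4-arylation, in which the aryl–rhodium species bound to the C2-symmetric diene adds to one enantioface of the (E)-enal and sets the benzylic junction stereocentre as (S) under catalyst control, while the diene ligand suppresses 1,2-addition to the aldehyde and the remote trisubstituted alkene is inert.

Step 3
Reactants: 7 (3S)-3-(4-hydroxyphenyl)-7-methyloct-6-enal
Product: 8 4-[(1E,3S)-1-acetoxy-7-methylocta-1,6-dien-3-yl]phenyl acetate
Conditions: Ac2O, KOAc (cat.), 110 °C
Reagents that add atoms: acetic anhydride, CC(=O)OC(C)=O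
Why: Phenol O-acetylation and base-mediated enol acetylation of the aldehyde take place together; enolization touches only C2, so the C3 stereocentre is safe, and the basic medium holds back the carbonyl-ene closure open to this citronellal-type aldehyde.

Step 4
Reactants: 8 4-[(1E,3S)-1-acetoxy-7-methylocta-1,6-dien-3-yl]phenyl acetate
Product: 9 4-[(1S,2R,4S)-4-bromo-2-formyl-3,3-dimethylcyclohexyl]phenyl acetate
Conditions: TBCO (2,4,4,6-tetrabromocyclohexa-2,5-dienone, 1.1 equiv), MeNO2, −20 → 0 °C
Reagents that add atoms: 2,4,4,6-tetrabromocyclohexa-2,5-dienone, O=C1C(Br)=CC(Br)(Br)C=C1Br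
Why: Proposed new method: TBCO hands Br+ reversibly to the trisubstituted C6=C7 alkene, the enol acetate carbon C2 opens the bromonium ion at the tertiary carbon C7 anti to bromine through a chair, and the acyloxycarbenium ion so formed passes its acetyl group to the 2,4,6-tribromophenoxide left by the reagent, which unveils the aldehyde. The closest known reaction types are bromonium-initiated cation–olefin cyclizations of prenyl-type alkenes with TBCO or Et2SBr·SbCl5Br, cationic cyclizations terminated by enol esters, and the acid cyclization of citral enamines to cyclocitral. Ring B closes in the 6-endo mode with respect to the bromonium ion (Markovnikov, new C–C bond at CMe2) while the enol double bond stays exocyclic. The new CHBr stereocentre is controlled by the aryl-bearing carbon from step 2: the aryl group lies equatorial in the chair, because an axial aryl group would be syn-diaxial to a methyl of CMe2, and anti opening places Br equatorial, hence 1,4-trans; the formyl-bearing carbon needs no control because step 5 turns it into CH2. The step needs 1,4-diastereoselectivity and site selectivity for Br+; the first should come from reversible bromonium formation draining both bromonium diastereomers through the favoured chair, the second from the higher nucleophilicity of the trisubstituted alkene over the enol acetate and the acetylated arene, whose weak donor ability also shuts down ipso or ortho capture.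

Step 5
Reactants: 9 4-[(1S,2R,4S)-4-bromo-2-formyl-3,3-dimethylcyclohexyl]phenyl acetate
Product: 10 4-[(1S,4S)-4-bromo-3,3-dimethylcyclohexyl]phenyl acetate
Conditions: RhCl(PPh3)3 (1.1 equiv), xylene, 130 °C
Reagents that add atoms: none
Why: Tsuji–Wilkinson decarbonylation (formyl C–H oxidative addition to monovalent rhodium, CO extrusion, C–H reductive elimination) replaces CHO by H to leave the ring CH2, without touching the aryl-bearing and CHBr stereocentres or the hindered secondary bromide.

Step 6
Reactants: 10 4-[(1S,4S)-4-bromo-3,3-dimethylcyclohexyl]phenyl acetate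
Product: 11 4-[(1S,4S)-4-bromo-3,3-dimethylcyclohexyl]phenol
Conditions: K2CO3 (cat.), MeOH, 0 °C → rt
Reagents that add atoms: none
Why: Base-catalysed transesterification (methanolysis) of the aryl acetate frees the phenol, and the neopentyl-type equatorial bromide is inert to methoxide at this temperature.

Step 7
Reactants: 11 4-[(1S,4S)-4-bromo-3,3-dimethylcyclohexyl]phenol
Product: 13 4-[(1S,4S)-4-bromo-3,3-dimethylcyclohexyl]-4-hydroxycyclohexa-2,5-dien-1-one, via para-hydroperoxy dienone 12 (not isolated)
Conditions: Oxone (2KHSO5·KHSO4·K2SO4), NaHCO3, MeCN/H2O, rt; then Me2S, 0 °C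
Reagents that add atoms: potassium peroxymonosulfate (the oxidant in Oxone), [K+].[O-]S(=O)(=O)OO
Why: Oxidative dearomatization: singlet oxygen released from KHSO5 under bicarbonate adds at the para position of the phenol to give the 4-hydroperoxy dienone, which Me2S reduces to the para-quinol; no phenoxenium ion is involved, so the benzylic C–H is not at risk.

Step 8
Reactants: 13 4-[(1S,4S)-4-bromo-3,3-dimethylcyclohexyl]-4-hydroxycyclohexa-2,5-dien-1-one
Product: 14 4-[(1S,4S)-4-bromo-3,3-dimethylcyclohexyl]-4-hydroxycyclohexan-1-one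
Conditions: H2 (1 atm), 5% Rh/Al2O3, EtOAc, rt
Reagents that add atoms: none
Why: Heterogeneous catalytic hydrogenation saturates both disubstituted enone C=C bonds under neutral conditions, where rhodium on alumina spares the tertiary C–O bond, the ketone and the C–Br bond, and leaves ring A locally mirror-symmetric.

Step 9
Reactants: 14 4-[(1S,4S)-4-bromo-3,3-dimethylcyclohexyl]-4-hydroxycyclohexan-1-one
Product: 15 4-[(1S,4S)-4-bromo-3,3-dimethylcyclohexyl]-4-(triethylsilyloxy)cyclohexan-1-one
Conditions: TESOTf, 2,6-lutidine, CH2Cl2, −78 → 0 °C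
Reagents that add atoms: triethylsilyl trifluoromethanesulfonate, CC[Si](CC)(CC)OS(=O)(=O)C(F)(F)F
Why: Silylation of the tertiary alcohol with a silyl triflate and a hindered pyridine base, under which the ketone is not enolized at low temperature, masks the OH for the enolate chemistry.

Step 10
Reactants: 15 4-[(1S,4S)-4-bromo-3,3-dimethylcyclohexyl]-4-(triethylsilyloxy)cyclohexan-1-one
Product: 17 (4S)-4-[(1S,4S)-4-bromo-3,3-dimethylcyclohexyl]-4-(triethylsilyloxy)cyclohex-1-en-1-yl trifluoromethanesulfonate, via lithium enolate 16 (not isolated)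
Conditions: (S,S)-bis(1-phenylethyl)amine·HCl, n-BuLi (2 equiv per amine salt), THF, −78 → 0 → −78 °C; 15, −78 °C; then N-(5-chloropyridin-2-yl)bis(trifluoromethanesulfonyl)imide, −78 → −20 °C
Reagents that add atoms: N-(5-chloropyridin-2-yl)-1,1,1-trifluoro-N-[(trifluoromethyl)sulfonyl]methanesulfonamide, FC(F)(F)S(=O)(=O)N(c1ccc(Cl)cn1)S(=O)(=O)C(F)(F)F
Why: Chiral lithium amide desymmetrization: the C2-symmetric amide with LiCl removes one of the two axial α-hydrogens of the conformationally biased ketone (cyclohexyl equatorial, silyloxy axial), which sets the carbinol stereocentre under reagent control, and the enolate, which cannot change arm without a proton source, is O-triflated.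

Step 11
Reactants: 17 (4S)-4-[(1S,4S)-4-bromo-3,3-dimethylcyclohexyl]-4-(triethylsilyloxy)cyclohex-1-en-1-yl trifluoromethanesulfonate
Product: 18 {[(1S)-1-[(1S,4S)-4-bromo-3,3-dimethylcyclohexyl]-4-methylcyclohex-3-en-1-yl]oxy}triethylsilane
Conditions: Pd(PPh3)4 (5 mol%), Me2Zn (2 equiv), THF, 0 → 50 °C
Reagents that add atoms: dimethylzinc, C[Zn]C
Why: Negishi coupling, in which zerovalent palladium inserts into the alkenyl C–OTf bond far faster than into the hindered secondary C(sp3)–Br bond and methyl transfer from zinc with reductive elimination installs the vinylic methyl group.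

Step 12
Reactants: 18 {[(1S)-1-[(1S,4S)-4-bromo-3,3-dimethylcyclohexyl]-4-methylcyclohex-3-en-1-yl]oxy}triethylsilane
Product: 19 (1S)-1-[(1S,4S)-4-bromo-3,3-dimethylcyclohexyl]-4-methylcyclohex-3-en-1-ol
Conditions: HF·pyridine, pyridine, THF, 0 °C → rt
Reagents that add atoms: none
Why: Fluoride-driven Si–O cleavage (desilylation) with a buffered reagent frees the tertiary alcohol without ionizing it or protonating the trisubstituted alkene.

Step 13
Reactants: 19 (1S)-1-[(1S,4S)-4-bromo-3,3-dimethylcyclohexyl]-4-methylcyclohex-3-en-1-ol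
Product: 20 (1R,2R,4S)-2-bromo-4-[(1S,4S)-4-bromo-3,3-dimethylcyclohexyl]-1-methyl-7-oxabicyclo[2.2.1]heptane
Conditions: NBS, CH2Cl2, 0 °C, dark
Reagents that add atoms: N-bromosuccinimide, BrN1C(=O)CCC1=O
Why: Transannular bromoetherification: of the reversibly formed bromonium ions only the one anti to the tertiary OH can be opened, the OH attacks the methyl-bearing carbon (Markovnikov) across a boat to close the ether bridge, so the methyl bridgehead follows from the carbinol centre and Br ends anti to oxygen (endo).

Compound list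
1 | 5-bromo-2-methylpent-2-ene | CC(C)=CCCBr | starting material
2 | (E)-3-(dimethylamino)acrolein | CN(C)/C=C/C=O | starting material
3 | 4-methylpent-3-enylmagnesium bromide | CC(C)=CCC[Mg]Br | intermediate
4 | bromomagnesium (1E)-1-(dimethylamino)-7-methylocta-1,6-dien-3-olate (racemic at C3) | CC(C)=CCCC(O[Mg]Br)/C=C/N(C)C | intermediate
5 | (2E)-7-methylocta-2,6-dienal | CC(C)=CCC/C=C/C=O | intermediate
6 | 4-hydroxyphenylboronic acid | OB(O)c1ccc(O)cc1 | starting material
7 | (3S)-3-(4-hydroxyphenyl)-7-methyloct-6-enal | O=CC[C@@H](c1ccc(O)cc1)CCC=C(C)C | intermediate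
8 | 4-[(1E,3S)-1-acetoxy-7-methylocta-1,6-dien-3-yl]phenyl acetate (E drawn, Z reacts alike) | CC(=O)O/C=C/[C@@H](c1ccc(OC(C)=O)cc1)CCC=C(C)C | intermediate
9 | 4-[(1S,2R,4S)-4-bromo-2-formyl-3,3-dimethylcyclohexyl]phenyl acetate (aryl and Br trans, formyl configuration immaterial) | CC1(C)[C@H](C=O)[C@@H](c2ccc(OC(C)=O)cc2)CC[C@@H]1Br | intermediate
10 | 4-[(1S,4S)-4-bromo-3,3-dimethylcyclohexyl]phenyl acetate | CC1(C)C[C@@H](c2ccc(OC(C)=O)cc2)CC[C@@H]1Br | intermediate
11 | 4-[(1S,4S)-4-bromo-3,3-dimethylcyclohexyl]phenol | CC1(C)C[C@@H](c2ccc(O)cc2)CC[C@@H]1Br | intermediate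
12 | 4-[(1S,4S)-4-bromo-3,3-dimethylcyclohexyl]-4-hydroperoxycyclohexa-2,5-dien-1-one | CC1(C)C[C@@H](C2(OO)C=CC(=O)C=C2)CC[C@@H]1Br | intermediate
13 | 4-[(1S,4S)-4-bromo-3,3-dimethylcyclohexyl]-4-hydroxycyclohexa-2,5-dien-1-one | CC1(C)C[C@@H](C2(O)C=CC(=O)C=C2)CC[C@@H]1Br | intermediate
14 | 4-[(1S,4S)-4-bromo-3,3-dimethylcyclohexyl]-4-hydroxycyclohexan-1-one | CC1(C)C[C@@H](C2(O)CCC(=O)CC2)CC[C@@H]1Br | intermediate
15 | 4-[(1S,4S)-4-bromo-3,3-dimethylcyclohexyl]-4-(triethylsilyloxy)cyclohexan-1-one | CC1(C)C[C@@H](C2(O[Si](CC)(CC)CC)CCC(=O)CC2)CC[C@@H]1Br | intermediate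
16 | lithium (4S)-4-[(1S,4S)-4-bromo-3,3-dimethylcyclohexyl]-4-(triethylsilyloxy)cyclohex-1-en-1-olate | CC1(C)C[C@@H]([C@@]2(O[Si](CC)(CC)CC)CC=C(O[Li])CC2)CC[C@@H]1Br | intermediate
17 | (4S)-4-[(1S,4S)-4-bromo-3,3-dimethylcyclohexyl]-4-(triethylsilyloxy)cyclohex-1-en-1-yl trifluoromethanesulfonate | CC1(C)C[C@@H]([C@@]2(O[Si](CC)(CC)CC)CC=C(OS(=O)(=O)C(F)(F)F)CC2)CC[C@@H]1Br | intermediate
18 | {[(1S)-1-[(1S,4S)-4-bromo-3,3-dimethylcyclohexyl]-4-methylcyclohex-3-en-1-yl]oxy}triethylsilane | CC1(C)C[C@@H]([C@@]2(O[Si](CC)(CC)CC)CC=C(C)CC2)CC[C@@H]1Br | intermediate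
19 | (1S)-1-[(1S,4S)-4-bromo-3,3-dimethylcyclohexyl]-4-methylcyclohex-3-en-1-ol | CC1(C)C[C@@H]([C@@]2(O)CC=C(C)CC2)CC[C@@H]1Br | intermediate
20 | (1R,2R,4S)-2-bromo-4-[(1S,4S)-4-bromo-3,3-dimethylcyclohexyl]-1-methyl-7-oxabicyclo[2.2.1]heptane | CC1(C)C[C@@H]([C@@]23CC[C@@](C)(O2)[C@H](Br)C3)CC[C@@H]1Br | target

Total step count: 13 steps. Longest linear sequence: 13 steps (1 to 20).

Steps most likely to fail

Step 4. Br+ may be taken up by the enol acetate double bond, or the bromonium ion may lose a methyl proton to give an allylic bromide before carbon attacks. If Br+ transfer is not reversible, facial selection at CHBr is lost. The fallback sets out from enol acetate 8 and uses divalent mercury in place of Br+. Hg(OCOCF3)2 in MeNO2 at −20 °C, followed by aqueous NaBr, should close the same ring by a mercurinium-initiated cation–olefin cyclization terminated by the enol ester, a known reaction class with reversible mercurinium formation and the same chair. It would give 4-[(1S,2R,4S)-4-(bromomercurio)-2-formyl-3,3-dimethylcyclohexyl]phenyl acetate F1. Brominolysis of the C–Hg bond with Br2 and LiBr in pyridine at 0 °C under O2, which goes with retention at carbon, comes back to the route at aldehyde 9.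

Step 10. The axial silyloxy group is syn-diaxial to the α-hydrogens that the base must remove, so deprotonation may be slow and arm selection poor. Proton exchange between enolate and unreacted ketone before triflation would erode it further. The fallback sets out from para-quinol 13 and moves the desymmetrization to the dienone stage. Silylation (TESOTf, 2,6-lutidine, CH2Cl2) would give 4-[(1S,4S)-4-bromo-3,3-dimethylcyclohexyl]-4-(triethylsilyloxy)cyclohexa-2,5-dien-1-one F4. A copper hydride-catalysed enantioselective mono-conjugate reduction (Cu(OAc)2, DTBM-SEGPHOS, (EtO)2MeSiH, t-BuOH, toluene) would follow, with the ligand antipode that leaves the C=C on the arm destined to carry CHBr. It would give (4R)-4-[(1S,4S)-4-bromo-3,3-dimethylcyclohexyl]-4-(triethylsilyloxy)cyclohex-2-en-1-one F5. 1,4-Reduction with LiBH(s-Bu)3 in THF at −78 °C generates the regiodefined lithium enolate 16, and its capture with N-(5-chloropyridin-2-yl)bis(trifluoromethanesulfonyl)imide comes back to the route at enol triflate 17.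

Step 5. The hindered formyl group may add to rhodium only slowly, at a temperature where β-hydride elimination from the secondary alkyl–rhodium intermediate (loss as a cyclohexene) or attack on the C–Br bond competes. The fallback sets out from aldehyde 9 and removes the carbon as CO2 by a radical path. Pinnick oxidation (NaClO2, NaH2PO4, 2-methylbut-2-ene, t-BuOH/H2O) would give (1R,3S,6S)-6-(4-acetoxyphenyl)-3-bromo-2,2-dimethylcyclohexane-1-carboxylic acid F2. Coupling with 1-hydroxypyridine-2(1H)-thione (DCC, DMAP, CH2Cl2, dark) would give 2-thioxopyridin-1(2H)-yl (1R,3S,6S)-6-(4-acetoxyphenyl)-3-bromo-2,2-dimethylcyclohexane-1-carboxylate F3. Visible-light irradiation with t-BuSH in THF (Barton reductive decarboxylation, tin-free) comes back to the route at aryl acetate 10.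

Further compounds
F1 | step 4 | 4-[(1S,2R,4S)-4-(bromomercurio)-2-formyl-3,3-dimethylcyclohexyl]phenyl acetate | CC1(C)[C@H](C=O)[C@@H](c2ccc(OC(C)=O)cc2)CC[C@@H]1[Hg]Br
F2 | step 5 | (1R,3S,6S)-6-(4-acetoxyphenyl)-3-bromo-2,2-dimethylcyclohexane-1-carboxylic acid | CC1(C)[C@H](C(=O)O)[C@@H](c2ccc(OC(C)=O)cc2)CC[C@@H]1Br
F3 | step 5 | 2-thioxopyridin-1(2H)-yl (1R,3S,6S)-6-(4-acetoxyphenyl)-3-bromo-2,2-dimethylcyclohexane-1-carboxylate | CC1(C)[C@H](C(=O)ON2C=CC=CC2=S)[C@@H](c2ccc(OC(C)=O)cc2)CC[C@@H]1Br
F4 | step 10 | 4-[(1S,4S)-4-bromo-3,3-dimethylcyclohexyl]-4-(triethylsilyloxy)cyclohexa-2,5-dien-1-one | CC1(C)C[C@@H](C2(O[Si](CC)(CC)CC)C=CC(=O)C=C2)CC[C@@H]1Br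
F5 | step 10 | (4R)-4-[(1S,4S)-4-bromo-3,3-dimethylcyclohexyl]-4-(triethylsilyloxy)cyclohex-2-en-1-one | CC1(C)C[C@@H]([C@@]2(O[Si](CC)(CC)CC)C=CC(=O)CC2)CC[C@@H]1Br
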